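**Plan**

1. Cuts: (a) the bond from the quaternary carbon to its E-alkenyl carbon, with allylic transposition, giving ring-bearing allylic phosphate 20 and chain alkyne 31; (b) in the ring (C1 = side-chain CH, C2 = CMe2, C3 = CHMe, C4 and C5 = CH2, C6 = C=CH2) the bonds C4–C5 and C1–C2.
2. Enabling feature: C5–C6–C1, with the exocyclic carbon on C6, is a masked acetone unit nucleophilic at both ends, and C4–C3(Me)–C2 is a masked 3-methylbut-3-en-2-one electrophilic at both ends, so one Michael/aldol [3+3] annulation closes the ring. Two ester groups on C5 and C1 activate the acetone unit and are removed; the C6 carbonyl becomes the methylidene; the C2 ketone carbon takes its second methyl from a cuprate.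
3. Ring, forward: annulation and decarboxylation (steps 1–2), C3 erased and reset by catalytic enantioselective enone isomerisation (3–4), cuprate addition/axial allylation for CMe2 and the trans C1 centre (5), methylenation and side-chain growth to 20 (6–11).
4. Chain, forward: iterative, reagent-controlled homologation of isopropyl boronic ester 21 to alkyne 31 (12–19).
5. Union: hydroalumination of 31 and copper-catalysed SN2′ substitution of 20 create the quaternary centre, the vinyl group and the E-alkene in the last step (20).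
6. Stereochemistry: ring C3 by catalysis, ring C1 relayed from C3, four chain centres by the chiral carbenoid reagent, quaternary centre by the copper catalyst.

Key step: step 1

Remark: in steps 4 and 20 the configuration is set by the catalyst, and the enantiomer (or pseudo-enantiomer) of the catalyst that gives the drawn product is meant; in step 20, L is a chiral 4,5-diphenylimidazolin-2-ylidene carrying an N-(2-sulfonatophenyl) and an N-(2,6-diethylphenyl) group, used as its silver complex Ag2L2 together with CuCl2·2H2O.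

**Route**

Step 1
Reactants: 1 dimethyl 3-oxopentanedioate; 2 3-methylbut-3-en-2-one
Product: 5 dimethyl 4,5-dimethyl-2-oxocyclohex-3-ene-1,3-dicarboxylate (stereoisomer mixture), via Michael adduct 3 (not isolated), via aldol adduct 4 (not isolated)
Conditions: piperidine (0.2 equiv), AcOH (0.2 equiv), toluene, slow addition of 2 at 20 °C, then reflux with water removal
Reagents that add atoms: none
Why: The amine/acid pair lets one doubly activated methylene of 1 add to the unsubstituted terminus of enone 2 (Michael addition, ring bond C4–C5), and the second activated methylene then attacks the methyl ketone carbonyl and loses water (Knoevenagel-type aldol condensation, ring bond C1–C2, formed as C=C). The closest known reaction type is the Michael–aldol [3+3] cyclohexenone annulation of acetonedicarboxylates and acetoacetates with enones. The ring closes by a 6-(enolendo)-exo-trig aldol addition followed by E1cB dehydration into conjugation with the ketone and the ester. The two sp3 stereocentres formed (ester-bearing C5 and methyl-bearing C3) are not controlled and need not be, because C5 loses its ester in step 2 and C3 is flattened in step 3 and reset in step 4. The step needs regioselective ring closure (diester methylene onto the methyl ketone, not the ketone CH3 onto the central carbonyl); this is secured by the much higher acidity of the CH2 between ketone and ester and by the enolised, poorly electrophilic central carbonyl, while slow addition of 2 secures mono-addition.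

Step 2
Reactants: 5 dimethyl 4,5-dimethyl-2-oxocyclohex-3-ene-1,3-dicarboxylate
Product: 7 (±)-3,4-dimethylcyclohex-2-en-1-one, via diacid 6 (not isolated)
Conditions: 6 M aq. HCl, AcOH, reflux
Reagents that add atoms: none
Why: Acidic ester hydrolysis followed by decarboxylation of both beta-keto acid units (the vinylogous one after deconjugation) should remove the two activating groups and leave the conjugated enone; no stereocentre needs control here.

Step 3
Reactants: 7 (±)-3,4-dimethylcyclohex-2-en-1-one
Product: 9 3,4-dimethylcyclohex-3-en-1-one, via potassium dienolate 8 (not isolated)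
Conditions: KOtBu (3 equiv), t-BuOH, 20 °C; inverse quench into cold aq. AcOH
Reagents that add atoms: none
Why: Thermodynamic gamma-deprotonation should give the endocyclic, fully substituted dienolate, and kinetic alpha-protonation (deconjugative protonation of a dienolate) should give the achiral beta,gamma-enone, which erases the uncontrolled methyl-bearing stereocentre.

Step 4
Reactants: 9 3,4-dimethylcyclohex-3-en-1-one
Product: 10 (4S)-3,4-dimethylcyclohex-2-en-1-one
Conditions: 9-amino-9-deoxy-epi-cinchona alkaloid primary amine (10 mol%), chloroacetic acid (20 mol%), toluene, −25 °C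
Reagents that add atoms: none
Why: Catalytic enantioselective olefin isomerisation by cooperative iminium–base catalysis: the amine forms a dienamine and the protonated quinuclidine delivers the proton to one face of the gamma-carbon, which sets the methyl-bearing centre (ring C3 of the target) as S, with conjugation as the driving force.

Step 5
Reactants: 10 (4S)-3,4-dimethylcyclohex-2-en-1-one
Product: 12 (2R,4S)-3,3,4-trimethyl-2-(prop-2-en-1-yl)cyclohexan-1-one, via lithium enolate 11 (not isolated)
Conditions: Me2CuLi, Et2O, 0 °C; then allyl bromide, HMPA, THF, −30 → 20 °C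
Reagents that add atoms: lithium dimethylcuprate, [Li+].C[Cu-]C; allyl bromide, C=CCBr
Why: Conjugate addition–enolate alkylation: the cuprate builds the gem-dimethyl carbon, and the regiodefined enolate should be allylated axially on the half-chair that keeps the C4 methyl pseudo-equatorial, opposite the pseudo-axial methyl of the new quaternary carbon, which places the allyl group trans to the ring methyl.

Step 6
Reactants: 12 (2R,4S)-3,3,4-trimethyl-2-(prop-2-en-1-yl)cyclohexan-1-one
Product: 13 (1S,3S)-2,2,3-trimethyl-6-methylidene-1-(prop-2-en-1-yl)cyclohexane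
Conditions: Zn, CH2Br2, TiCl4, THF/CH2Cl2, 0 → 20 °C
Reagents that add atoms: dibromomethane, BrCBr
Why: Takai–Lombardo methylenation is non-basic and works on hindered enolisable ketones, so the helper carbonyl should become the exocyclic methylidene without epimerising the adjacent allyl-bearing centre.

Step 7
Reactants: 13 (1S,3S)-2,2,3-trimethyl-6-methylidene-1-(prop-2-en-1-yl)cyclohexane
Product: 15 3-[(1S,3S)-2,2,3-trimethyl-6-methylidenecyclohexyl]propan-1-ol, via alkylborane 14 (not isolated)
Conditions: Sia2BH, THF, 0 °C; then NaOH, H2O2, 0 → 20 °C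
Reagents that add atoms: hydrogen peroxide, OO
Why: Hydroboration–oxidation with the bulky dialkylborane should select the monosubstituted allyl alkene over the hindered 1,1-disubstituted ring alkene and give the anti-Markovnikov primary alcohol.

Step 8
Reactants: 15 3-[(1S,3S)-2,2,3-trimethyl-6-methylidenecyclohexyl]propan-1-ol
Product: 16 3-[(1S,3S)-2,2,3-trimethyl-6-methylidenecyclohexyl]propanal
Conditions: Dess–Martin periodinane, NaHCO3, CH2Cl2, 20 °C
Reagents that add atoms: none
Why: Dess–Martin oxidation should take the primary alcohol to the aldehyde under buffered conditions that leave the alkene untouched.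

Step 9
Reactants: 16 3-[(1S,3S)-2,2,3-trimethyl-6-methylidenecyclohexyl]propanal
Product: 17 (1S,3S)-1-(but-3-yn-1-yl)-2,2,3-trimethyl-6-methylidenecyclohexane
Conditions: dimethyl (1-diazo-2-oxopropyl)phosphonate, K2CO3, MeOH, 0 → 20 °C
Reagents that add atoms: dimethyl (1-diazo-2-oxopropyl)phosphonate, COP(=O)(OC)C(=[N+]=[N-])C(C)=O
Why: The Ohira–Bestmann variant of the Seyferth–Gilbert homologation should convert the aldehyde into the terminal alkyne with one added carbon under mild carbonate conditions.

Step 10
Reactants: 17 (1S,3S)-1-(but-3-yn-1-yl)-2,2,3-trimethyl-6-methylidenecyclohexane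
Product: 19 (2E)-3-methyl-5-[(1S,3S)-2,2,3-trimethyl-6-methylidenecyclohexyl]pent-2-en-1-ol, via alkenylalane 18 (not isolated)
Conditions: Me3Al, Cp2ZrCl2 (0.25 equiv), CH2Cl2, 0 → 20 °C; then n-BuLi, THF, −78 °C; (CH2O)n, −78 → 20 °C
Reagents that add atoms: trimethylaluminium, C[Al](C)C; paraformaldehyde (as formaldehyde), C=O
Why: Negishi zirconium-catalysed carboalumination adds methyl and aluminium syn across the alkyne with methyl on the internal carbon, and hydroxymethylation of the derived alanate goes with retention, which fixes the E trisubstituted alkene.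

Step 11
Reactants: 19 (2E)-3-methyl-5-[(1S,3S)-2,2,3-trimethyl-6-methylidenecyclohexyl]pent-2-en-1-ol
Product: 20 diethyl (2E)-3-methyl-5-[(1S,3S)-2,2,3-trimethyl-6-methylidenecyclohexyl]pent-2-en-1-yl phosphate
Conditions: ClP(O)(OEt)2, pyridine, DMAP (cat.), CH2Cl2, 0 °C
Reagents that add atoms: diethyl chlorophosphate, CCOP(Cl)(=O)OCC
Why: Phosphorylation of the primary allylic alcohol installs the leaving group for the copper-catalysed SN2′ step.

Step 12
Reactants: 21 4,4,5,5-tetramethyl-2-(propan-2-yl)-1,3,2-dioxaborolane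
Product: 22 (S)-4,4,5,5-tetramethyl-2-(3-methylbutan-2-yl)-1,3,2-dioxaborolane
Conditions: (R)-MeCH(SnMe3)OTIB (TIB = 2,4,6-triisopropylbenzoyl), n-BuLi, Et2O, −78 °C; then 21, −78 → 35 °C
Reagents that add atoms: (R)-1-(trimethylstannyl)ethyl 2,4,6-triisopropylbenzoate, C[Sn](C)(C)[C@H](C)OC(=O)c1c(C(C)C)cc(C(C)C)cc1C(C)C
Why: Lithiation–borylation: tin–lithium exchange and borylation proceed with retention and the 1,2-metallate shift with inversion at the carbenoid carbon, so the reagent alone sets the methyl centre next to the isopropyl group.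

Step 13
Reactants: 22 (S)-4,4,5,5-tetramethyl-2-(3-methylbutan-2-yl)-1,3,2-dioxaborolane
Product: 24 (R)-2-(3,4-dimethylpentyl)-4,4,5,5-tetramethyl-1,3,2-dioxaborolane, via boronic ester 23 (not isolated)
Conditions: BrCH2Cl, n-BuLi, Et2O, −78 → 20 °C; repeated once in the same flask
Reagents that add atoms: bromochloromethane, ClCBr
Why: Matteson homologation with (chloromethyl)lithium, run twice, inserts two CH2 groups by 1,2-migration with retention at the migrating stereocentre.

Step 14
Reactants: 24 (R)-2-(3,4-dimethylpentyl)-4,4,5,5-tetramethyl-1,3,2-dioxaborolane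
Product: 25 2-[(2S,5R)-5,6-dimethylheptan-2-yl]-4,4,5,5-tetramethyl-1,3,2-dioxaborolane
Conditions: (R)-MeCH(SnMe3)OTIB, n-BuLi, Et2O, −78 °C; then 24, −78 → 35 °C
Reagents that add atoms: (R)-1-(trimethylstannyl)ethyl 2,4,6-triisopropylbenzoate, C[Sn](C)(C)[C@H](C)OC(=O)c1c(C(C)C)cc(C(C)C)cc1C(C)C
Why: The same lithiation–borylation sets the first of the two vicinal methyl centres by reagent control, four atoms away from the existing one.

Step 15
Reactants: 25 2-[(2S,5R)-5,6-dimethylheptan-2-yl]-4,4,5,5-tetramethyl-1,3,2-dioxaborolane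
Product: 26 2-[(2S,3S,6R)-3,6,7-trimethyloctan-2-yl]-4,4,5,5-tetramethyl-1,3,2-dioxaborolane
Conditions: (R)-MeCH(SnMe3)OTIB, n-BuLi, Et2O, −78 °C; then 25, −78 → 35 °C
Reagents that add atoms: (R)-1-(trimethylstannyl)ethyl 2,4,6-triisopropylbenzoate, C[Sn](C)(C)[C@H](C)OC(=O)c1c(C(C)C)cc(C(C)C)cc1C(C)C
Why: A second lithiation–borylation on the secondary boronic ester sets the adjacent methyl centre anti to the first, again by the reagent and not by the substrate, the existing centre migrating with retention.

Step 16
Reactants: 26 2-[(2S,3S,6R)-3,6,7-trimethyloctan-2-yl]-4,4,5,5-tetramethyl-1,3,2-dioxaborolane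
Product: 28 2-[(3R,4S,7R)-3,4,7,8-tetramethylnonyl]-4,4,5,5-tetramethyl-1,3,2-dioxaborolane, via boronic ester 27 (not isolated)
Conditions: BrCH2Cl, n-BuLi, Et2O, −78 → 20 °C; repeated once in the same flask
Reagents that add atoms: bromochloromethane, ClCBr
Why: Double Matteson homologation inserts the second CH2–CH2 spacer with retention at the migrating carbon.

Step 17
Reactants: 28 2-[(3R,4S,7R)-3,4,7,8-tetramethylnonyl]-4,4,5,5-tetramethyl-1,3,2-dioxaborolane
Product: 29 2-[(2R,5R,6S,9R)-5,6,9,10-tetramethylundecan-2-yl]-4,4,5,5-tetramethyl-1,3,2-dioxaborolane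
Conditions: (S)-MeCH(SnMe3)OTIB, n-BuLi, Et2O, −78 °C; then 28, −78 → 35 °C
Reagents that add atoms: (S)-1-(trimethylstannyl)ethyl 2,4,6-triisopropylbenzoate, C[Sn](C)(C)[C@@H](C)OC(=O)c1c(C(C)C)cc(C(C)C)cc1C(C)C
Why: Lithiation–borylation with the enantiomeric reagent sets the last methyl centre, the future allylic centre of the target, by reagent control.

Step 18
Reactants: 29 2-[(2R,5R,6S,9R)-5,6,9,10-tetramethylundecan-2-yl]-4,4,5,5-tetramethyl-1,3,2-dioxaborolane
Product: 30 (3R,6R,7S,10R)-3,6,7,10,11-pentamethyldodec-1-en-2-yl N,N-diisopropylcarbamate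
Conditions: CH2=CHOC(O)N(iPr)2, LDA, THF, −78 °C; then 29; I2, MeOH, −78 → 20 °C; NaOMe
Reagents that add atoms: vinyl N,N-diisopropylcarbamate, C=COC(=O)N(C(C)C)C(C)C
Why: Zweifel olefination with the alpha-lithiated vinyl carbamate: iodine triggers the stereoretentive 1,2-migration of the secondary alkyl group and methoxide the anti elimination of boron and iodide, giving the 1,1-disubstituted alkenyl carbamate.

Step 19
Reactants: 30 (3R,6R,7S,10R)-3,6,7,10,11-pentamethyldodec-1-en-2-yl N,N-diisopropylcarbamate
Product: 31 (3R,6R,7S,10R)-3,6,7,10,11-pentamethyldodec-1-yne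
Conditions: LDA (3 equiv), THF, −78 → 0 °C; aq. NH4Cl
Reagents that add atoms: none
Why: Base-induced 1,2-elimination of the carbamate from the alkenyl carbamate should give the terminal alkyne without touching the adjacent stereocentre.

Step 20
Reactants: 31 (3R,6R,7S,10R)-3,6,7,10,11-pentamethyldodec-1-yne; 20 diethyl (2E)-3-methyl-5-[(1S,3S)-2,2,3-trimethyl-6-methylidenecyclohexyl]pent-2-en-1-yl phosphate
Product: 33 (1S,3S)-1-[(3S,4E,6R,9R,10S,13R)-3-ethenyl-3,6,9,10,13,14-hexamethylpentadec-4-en-1-yl]-2,2,3-trimethyl-6-methylidenecyclohexane, via alkenylalane 32 (not isolated)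
Conditions: 31, iBu2AlH (1.0 equiv), hexane, 55 °C; then phosphate 20, CuCl2·2H2O (2 mol%), Ag2L2 (1 mol%), THF, −15 °C
Reagents that add atoms: none
Why: Syn hydroalumination gives the E-alkenylalane, and NHC–copper-catalysed enantioselective allylic substitution should deliver the alkenyl group to the methyl-bearing carbon of the E allylic phosphate in SN2′ fashion, creating the quaternary centre (S, catalyst control) together with the vinyl group and keeping the E alkene.

**Compound list**

1 | dimethyl 3-oxopentanedioate | COC(=O)CC(=O)CC(=O)OC | starting material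
2 | 3-methylbut-3-en-2-one | CC(=O)C(C)=C | starting material
3 | dimethyl 2-(2-methyl-3-oxobutyl)-3-oxopentanedioate (not isolated) | COC(=O)CC(=O)C(CC(C)C(C)=O)C(=O)OC | intermediate
4 | dimethyl 4-hydroxy-4,5-dimethyl-2-oxocyclohexane-1,3-dicarboxylate (not isolated) | COC(=O)C1CC(C)C(C)(O)C(C(=O)OC)C1=O | intermediate
5 | dimethyl 4,5-dimethyl-2-oxocyclohex-3-ene-1,3-dicarboxylate (stereoisomer mixture) | COC(=O)C1CC(C)C(C)=C(C(=O)OC)C1=O | intermediate
6 | 4,5-dimethyl-2-oxocyclohex-3-ene-1,3-dicarboxylic acid (not isolated) | OC(=O)C1CC(C)C(C)=C(C(O)=O)C1=O | intermediate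
7 | (±)-3,4-dimethylcyclohex-2-en-1-one | CC1CCC(=O)C=C1C | intermediate
8 | potassium 3,4-dimethylcyclohexa-1,3-dien-1-olate (not isolated) | [K+].[O-]C1=CC(C)=C(C)CC1 | intermediate
9 | 3,4-dimethylcyclohex-3-en-1-one | CC1=C(C)CC(=O)CC1 | intermediate
10 | (4S)-3,4-dimethylcyclohex-2-en-1-one | O=C1CC[C@H](C)C(C)=C1 | intermediate
11 | lithium (4S)-3,3,4-trimethylcyclohex-1-en-1-olate (not isolated) | [Li+].[O-]C1=CC(C)(C)[C@@H](C)CC1 | intermediate
12 | (2R,4S)-3,3,4-trimethyl-2-(prop-2-en-1-yl)cyclohexan-1-one (allyl trans to the C4 methyl) | C=CC[C@H]1C(=O)CC[C@H](C)C1(C)C | intermediate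
13 | (1S,3S)-2,2,3-trimethyl-6-methylidene-1-(prop-2-en-1-yl)cyclohexane | C=CC[C@H]1C(=C)CC[C@H](C)C1(C)C | intermediate
14 | bis(3-methylbutan-2-yl){3-[(1S,3S)-2,2,3-trimethyl-6-methylidenecyclohexyl]propyl}borane (not isolated) | CC(C)C(C)B(CCC[C@H]1C(=C)CC[C@H](C)C1(C)C)C(C)C(C)C | intermediate
15 | 3-[(1S,3S)-2,2,3-trimethyl-6-methylidenecyclohexyl]propan-1-ol | OCCC[C@H]1C(=C)CC[C@H](C)C1(C)C | intermediate
16 | 3-[(1S,3S)-2,2,3-trimethyl-6-methylidenecyclohexyl]propanal | O=CCC[C@H]1C(=C)CC[C@H](C)C1(C)C | intermediate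
17 | (1S,3S)-1-(but-3-yn-1-yl)-2,2,3-trimethyl-6-methylidenecyclohexane | C#CCC[C@H]1C(=C)CC[C@H](C)C1(C)C | intermediate
18 | dimethyl{(1E)-2-methyl-4-[(1S,3S)-2,2,3-trimethyl-6-methylidenecyclohexyl]but-1-en-1-yl}alane (not isolated) | C[Al](C)/C=C(\C)CC[C@H]1C(=C)CC[C@H](C)C1(C)C | intermediate
19 | (2E)-3-methyl-5-[(1S,3S)-2,2,3-trimethyl-6-methylidenecyclohexyl]pent-2-en-1-ol | OC/C=C(\C)CC[C@H]1C(=C)CC[C@H](C)C1(C)C | intermediate
20 | diethyl (2E)-3-methyl-5-[(1S,3S)-2,2,3-trimethyl-6-methylidenecyclohexyl]pent-2-en-1-yl phosphate | CCOP(=O)(OCC)OC/C=C(\C)CC[C@H]1C(=C)CC[C@H](C)C1(C)C | intermediate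
21 | 4,4,5,5-tetramethyl-2-(propan-2-yl)-1,3,2-dioxaborolane | CC(C)B1OC(C)(C)C(C)(C)O1 | starting material
22 | (S)-4,4,5,5-tetramethyl-2-(3-methylbutan-2-yl)-1,3,2-dioxaborolane | CC(C)[C@H](C)B1OC(C)(C)C(C)(C)O1 | intermediate
23 | (R)-2-(2,3-dimethylbutyl)-4,4,5,5-tetramethyl-1,3,2-dioxaborolane (not isolated) | CC(C)[C@H](C)CB1OC(C)(C)C(C)(C)O1 | intermediate
24 | (R)-2-(3,4-dimethylpentyl)-4,4,5,5-tetramethyl-1,3,2-dioxaborolane | CC(C)[C@H](C)CCB1OC(C)(C)C(C)(C)O1 | intermediate
25 | 2-[(2S,5R)-5,6-dimethylheptan-2-yl]-4,4,5,5-tetramethyl-1,3,2-dioxaborolane | CC(C)[C@H](C)CC[C@H](C)B1OC(C)(C)C(C)(C)O1 | intermediate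
26 | 2-[(2S,3S,6R)-3,6,7-trimethyloctan-2-yl]-4,4,5,5-tetramethyl-1,3,2-dioxaborolane | CC(C)[C@H](C)CC[C@H](C)[C@H](C)B1OC(C)(C)C(C)(C)O1 | intermediate
27 | 2-[(2R,3S,6R)-2,3,6,7-tetramethyloctyl]-4,4,5,5-tetramethyl-1,3,2-dioxaborolane (not isolated) | CC(C)[C@H](C)CC[C@H](C)[C@H](C)CB1OC(C)(C)C(C)(C)O1 | intermediate
28 | 2-[(3R,4S,7R)-3,4,7,8-tetramethylnonyl]-4,4,5,5-tetramethyl-1,3,2-dioxaborolane | CC(C)[C@H](C)CC[C@H](C)[C@H](C)CCB1OC(C)(C)C(C)(C)O1 | intermediate
29 | 2-[(2R,5R,6S,9R)-5,6,9,10-tetramethylundecan-2-yl]-4,4,5,5-tetramethyl-1,3,2-dioxaborolane | CC(C)[C@H](C)CC[C@H](C)[C@H](C)CC[C@@H](C)B1OC(C)(C)C(C)(C)O1 | intermediate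
30 | (3R,6R,7S,10R)-3,6,7,10,11-pentamethyldodec-1-en-2-yl N,N-diisopropylcarbamate | C=C(OC(=O)N(C(C)C)C(C)C)[C@H](C)CC[C@@H](C)[C@@H](C)CC[C@@H](C)C(C)C | intermediate
31 | (3R,6R,7S,10R)-3,6,7,10,11-pentamethyldodec-1-yne | C#C[C@H](C)CC[C@@H](C)[C@@H](C)CC[C@@H](C)C(C)C | intermediate
32 | bis(2-methylpropyl)[(1E,3R,6R,7S,10R)-3,6,7,10,11-pentamethyldodec-1-en-1-yl]alane (not isolated) | CC(C)C[Al](CC(C)C)/C=C/[C@H](C)CC[C@@H](C)[C@@H](C)CC[C@@H](C)C(C)C | intermediate
33 | (1S,3S)-1-[(3S,4E,6R,9R,10S,13R)-3-ethenyl-3,6,9,10,13,14-hexamethylpentadec-4-en-1-yl]-2,2,3-trimethyl-6-methylidenecyclohexane | C=C[C@@](C)(/C=C/[C@H](C)CC[C@@H](C)[C@@H](C)CC[C@@H](C)C(C)C)CC[C@H]1C(=C)CC[C@H](C)C1(C)C | target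

**Step count and risks**

Total steps: 20. Longest linear sequence: 12 (steps 1–11, then step 20); the chain branch is 8 steps (12–19) before the union.

Step 4. The isomerisation of the tetrasubstituted beta,gamma-enone may stall at the conjugation equilibrium, or the gamma-protonation may occur with poor facial selectivity, so that 10 would be formed in low enantiomeric purity. The fallback replaces catalysis by resolution and sets out from racemic enone 7. Addition of lithiated (S)-N,S-dimethyl-S-phenylsulfoximine (n-BuLi, THF, −78 °C) to the carbonyl group should give two diastereomeric carbinols: (4S)-3,4-dimethyl-1-{[(S)-N-methyl-S-phenylsulfonimidoyl]methyl}cyclohex-2-en-1-ol F1 and its (4R) diastereomer (4R)-3,4-dimethyl-1-{[(S)-N-methyl-S-phenylsulfonimidoyl]methyl}cyclohex-2-en-1-ol F2. These are separated on silica, and thermolysis of F1 (toluene, 110 °C) releases the sulfoximine and returns the route at 10.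

Step 5. C-Allylation of the hindered enolate may be slow, so that proton exchange between enolate and product causes loss of regiochemical integrity, over-allylation and erosion of the trans selectivity. The fallback sets out from 10 and changes the bond-forming event to a palladium-mediated one. After the same cuprate addition, enolate 11 is captured on oxygen with allyl chloroformate to give allyl (4S)-3,3,4-trimethylcyclohex-1-en-1-yl carbonate F3. Pd(PPh3)4 in THF at 20 °C then effects decarboxylative Tsuji allylation under neutral conditions, the regiodefined palladium enolate being allylated on the face opposite the axial methyl group, and the route is rejoined at 12.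

Step 20. Hydroalumination of the alpha-branched alkyne may be incomplete or accompanied by alkyne deprotonation and isobutyl transfer, and the copper step may lose SN2′ or facial selectivity with two valuable fragments. The fallback sets out from 31 and 20 and uses an isolable boron nucleophile. Hydroboration of 31 with pinacolborane catalysed by Cp2ZrHCl should give 4,4,5,5-tetramethyl-2-[(1E,3R,6R,7S,10R)-3,6,7,10,11-pentamethyldodec-1-en-1-yl]-1,3,2-dioxaborolane F4, which can be purified. NHC–copper-catalysed allylic substitution with 20 (CuCl, chiral imidazolinium sulfonate, NaOMe, THF) then proceeds by boron-to-copper exchange and comes back to the route at 33.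

**Further compounds**

F1 | step 4 | (4S)-3,4-dimethyl-1-{[(S)-N-methyl-S-phenylsulfonimidoyl]methyl}cyclohex-2-en-1-ol (carbinol configuration not assigned) | OC1(C[S@@](=O)(=NC)c2ccccc2)CC[C@H](C)C(C)=C1
F2 | step 4 | (4R)-3,4-dimethyl-1-{[(S)-N-methyl-S-phenylsulfonimidoyl]methyl}cyclohex-2-en-1-ol (carbinol configuration not assigned) | OC1(C[S@@](=O)(=NC)c2ccccc2)CC[C@@H](C)C(C)=C1
F3 | step 5 | allyl (4S)-3,3,4-trimethylcyclohex-1-en-1-yl carbonate | C=CCOC(=O)OC1=CC(C)(C)[C@@H](C)CC1
F4 | step 20 | 4,4,5,5-tetramethyl-2-[(1E,3R,6R,7S,10R)-3,6,7,10,11-pentamethyldodec-1-en-1-yl]-1,3,2-dioxaborolane | CC(C)[C@H](C)CC[C@H](C)[C@H](C)CC[C@@H](C)/C=C/B1OC(C)(C)C(C)(C)O1
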